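**Retrosynthetic overview** (disconnections listed from the first bond made to the last)
1. Lower half: the benzylic C–C bond comes from acetoacetate alkylation (1 + 2 → 3), then deacylative diazo transfer gives the carbene precursor 4.
2. Key disconnection, the ester O–C(α) bond: a new enantioselective O–H insertion of the carbene from 4 into acrylic acid 5 gives acrylate 6 and sets the only stereocentre, (R).
3. Aryl–vinyl C–C bond: carboxylate-directed ortho C–H olefination of 2,3-dimethoxyphenylacetic acid 7 with 6 gives 8. Acid 7 has one free ortho position, which fixes the ring pattern and leaves the CH2CO2H free.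
4. Last: global O-demethylation of 8 (four ArOMe, one CO2Me) gives salvianolic acid D 10, via silyl intermediate 9.
5. No ring is formed; both benzene rings are bought (1 and 7).

Assumption: the sense of induction in step 3 cannot be predicted, so the enantiomer of the chiral phosphoric acid that gives (R)-6 is picked in a first screening run (both enantiomers are accessible).

**Step 1**
Reactants: 1 3,4-dimethoxybenzyl chloride; 2 methyl acetoacetate (2 equiv)
Product: 3 methyl 2-[(3,4-dimethoxyphenyl)methyl]-3-oxobutanoate (racemic)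
Conditions: K2CO3 (1.5 equiv), NaI (10 mol%), acetone, reflux
Reagents that add atoms: none
Why: SN2 C-alkylation of the stabilised acetoacetate enolate with an iodide-activated benzylic chloride, with excess 2 suppressing dialkylation; the new centre is racemic and is erased in step 2.

**Step 2**
Reactants: 3 methyl 2-[(3,4-dimethoxyphenyl)methyl]-3-oxobutanoate
Product: 4 methyl 2-diazo-3-(3,4-dimethoxyphenyl)propanoate
Conditions: p-ABSA (1.2 equiv), DBU (1.5 equiv), MeCN, 0 °C to rt
Reagents that add atoms: 4-acetamidobenzenesulfonyl azide (p-ABSA), CC(=O)Nc1ccc(cc1)S(=O)(=O)N=[N+]=[N-]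
Why: Regitz deacylative diazo transfer, in which the DBU enolate adds to the sulfonyl azide and the adduct fragments with transfer of the acetyl group to the sulfonamide nitrogen, leaving the α-alkyl-α-diazo ester.

**Step 3**
Reactants: 4 methyl 2-diazo-3-(3,4-dimethoxyphenyl)propanoate; 5 acrylic acid (1.5 equiv)
Product: 6 methyl (2R)-3-(3,4-dimethoxyphenyl)-2-(prop-2-enoyloxy)propanoate
Conditions: Rh2(TPA)4 (1 mol%), SPINOL-derived chiral phosphoric acid STRIP (5 mol%, enantiomer that gives R), CHCl3, −20 °C, 4 added over 3 h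
Reagents that add atoms: none
Why: Proposed new method: enantioselective carboxylic acid O–H insertion of an α-alkyl, β-hydrogen-bearing rhodium carbene. Rh2(TPA)4 expels N2 from 4 and the carbonyl oxygen of acrylic acid adds to the electrophilic carbene faster than 1,2-hydride shift (bulky triphenylacetate ligands, low temperature, acid in excess, diazo kept dilute to avoid pyrazoline formation), which forms the key O–C2 bond. The resulting enol is then protonated at C2 on one face by the chiral phosphoric acid acting as a bifunctional proton shuttle, which sets (R); the much stronger phosphoric acid should outrun the dimerised acrylic acid as proton-transfer catalyst. The closest known reaction type is Rh(II)/chiral proton-shuttle (phosphoric acid or guanidine) co-catalysed asymmetric O–H insertion of α-aryl diazo carbonyl compounds, together with racemic Rh-catalysed acid O–H insertion.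

**Step 4**
Reactants: 6 methyl (2R)-3-(3,4-dimethoxyphenyl)-2-(prop-2-enoyloxy)propanoate; 7 2-(2,3-dimethoxyphenyl)acetic acid (1.5 equiv)
Product: 8 2-[6-[(1E)-3-{[(2R)-3-(3,4-dimethoxyphenyl)-1-methoxy-1-oxopropan-2-yl]oxy}-3-oxoprop-1-en-1-yl]-2,3-dimethoxyphenyl]acetic acid
Conditions: Pd(OAc)2 (5 mol%), Ac-Ile-OH (10 mol%), KHCO3 (2 equiv), O2 (1 atm), t-AmOH, 85 °C; then 1 M HCl work-up
Reagents that add atoms: none
Why: Carboxylate-directed, amino-acid-ligand-accelerated Pd(II) ortho C–H olefination (oxidative Heck, Fujiwara–Moritani type), where the single ortho C–H of 7 gives one regioisomer, β-hydride elimination gives the E-alkene, and the weak base leaves the α-acyloxy ester centre untouched.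

**Step 5**
Reactants: 8 2-[6-[(1E)-3-{[(2R)-3-(3,4-dimethoxyphenyl)-1-methoxy-1-oxopropan-2-yl]oxy}-3-oxoprop-1-en-1-yl]-2,3-dimethoxyphenyl]acetic acid
Product: 10 salvianolic acid D, via hexakis(trimethylsilyl) derivative 9 (not isolated)
Conditions: TMSI (15 equiv), quinoline, 130 °C, Ar; then 1 M HCl, EtOAc, rt; RP-HPLC
Reagents that add atoms: iodotrimethylsilane (TMSI), C[Si](C)(C)I (its Me3Si groups are in 9 only; 10 keeps no reagent atom other than H from water)
Why: Global silyl-iodide dealkylation, in which TMSI activates the ether and ester oxygens and iodide removes the five methyl groups by SN2 at methyl (far faster than at the hindered secondary ester carbon), quinoline buffers HI so the E-enoate, the internal ester and the (R) centre survive, and aqueous acid hydrolyses the silyl groups.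

**Compound list**
1 | 3,4-dimethoxybenzyl chloride | COc1ccc(CCl)cc1OC | starting material
2 | methyl acetoacetate | COC(=O)CC(C)=O | starting material
3 | methyl 2-[(3,4-dimethoxyphenyl)methyl]-3-oxobutanoate (racemic) | COC(=O)C(Cc1ccc(OC)c(OC)c1)C(C)=O | intermediate
4 | methyl 2-diazo-3-(3,4-dimethoxyphenyl)propanoate | COC(=O)C(=[N+]=[N-])Cc1ccc(OC)c(OC)c1 | intermediate
5 | acrylic acid | C=CC(=O)O | starting material
6 | methyl (2R)-3-(3,4-dimethoxyphenyl)-2-(prop-2-enoyloxy)propanoate | C=CC(=O)O[C@H](Cc1ccc(OC)c(OC)c1)C(=O)OC | intermediate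
7 | 2-(2,3-dimethoxyphenyl)acetic acid | COc1cccc(CC(=O)O)c1OC | starting material
8 | 2-[6-[(1E)-3-{[(2R)-3-(3,4-dimethoxyphenyl)-1-methoxy-1-oxopropan-2-yl]oxy}-3-oxoprop-1-en-1-yl]-2,3-dimethoxyphenyl]acetic acid | OC(=O)Cc1c(/C=C/C(=O)O[C@H](Cc2ccc(OC)c(OC)c2)C(=O)OC)ccc(OC)c1OC | intermediate
9 | hexakis(trimethylsilyl) derivative of 10 (two trimethylsilyl esters, four aryl trimethylsilyl ethers; E, R) | C[Si](C)(C)OC(=O)Cc1c(/C=C/C(=O)O[C@H](Cc2ccc(O[Si](C)(C)C)c(O[Si](C)(C)C)c2)C(=O)O[Si](C)(C)C)ccc(O[Si](C)(C)C)c1O[Si](C)(C)C | intermediate (not isolated)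
10 | salvianolic acid D, (2R)-2-{[(2E)-3-[2-(carboxymethyl)-3,4-dihydroxyphenyl]prop-2-enoyl]oxy}-3-(3,4-dihydroxyphenyl)propanoic acid | O=C(O)Cc1c(/C=C/C(=O)O[C@H](Cc2ccc(O)c(O)c2)C(=O)O)ccc(O)c1O | target

**Totals**
Total step count: 5. Longest linear sequence: 5 steps (1 → 3 → 4 → 6 → 8 → 10); 7 enters at step 4.

**Steps most likely to fail**

Step 3 (the proposed new insertion). The risks are 1,2-hydride shift of the carbene to the cinnamate, low ee from proton transfer mediated by acrylic acid itself, and dipolar cycloaddition of the diazo ester to the acrylate. The fallback uses known chemistry only; it sets out from 4 and comes back at 6. Dimethyldioxirane (acetone, 0 °C) oxidises the diazo ester to methyl 3-(3,4-dimethoxyphenyl)-2-oxopropanoate F1. An (R)-selective ketoreductase (NADPH, glucose/GDH recycling, pH 7 buffer/DMSO) reduces it to methyl (2R)-3-(3,4-dimethoxyphenyl)-2-hydroxypropanoate F2. Acryloyl chloride and Et3N (CH2Cl2, −20 °C) acylate the alcohol with retention to give 6.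

Step 5 (global demethylation). The risks are cleavage of the internal ester, a low yield at 130 °C, and lactonisation of the CH2CO2H onto the neighbouring phenol (reopened by brief aqueous bicarbonate under argon). The fallback changes the protecting-group strategy to benzyl so that the end is a −78 °C debenzylation; it sets out from 7 (and uses 5 again) and comes back at 10. BBr3 (CH2Cl2, −78 °C to rt) demethylates 7 to 2-(2,3-dihydroxyphenyl)acetic acid F3. BnBr/K2CO3 (DMF) gives benzyl 2-[2,3-bis(benzyloxy)phenyl]acetate F4, and LiOH (THF/H2O) gives 2-[2,3-bis(benzyloxy)phenyl]acetic acid F5. Commercial 3,4-bis(benzyloxy)benzyl chloride and benzyl acetoacetate go through the chemistry of steps 1–3: alkylation gives benzyl 2-{[3,4-bis(benzyloxy)phenyl]methyl}-3-oxobutanoate F6, diazo transfer gives benzyl 3-[3,4-bis(benzyloxy)phenyl]-2-diazopropanoate F7, and O–H insertion into 5 under the step 3 conditions gives benzyl (2R)-3-[3,4-bis(benzyloxy)phenyl]-2-(prop-2-enoyloxy)propanoate F8. C–H olefination of F5 with F8 as in step 4 gives 2-[2,3-bis(benzyloxy)-6-[(1E)-3-{[(2R)-1-(benzyloxy)-3-[3,4-bis(benzyloxy)phenyl]-1-oxopropan-2-yl]oxy}-3-oxoprop-1-en-1-yl]phenyl]acetic acid F9. BCl3 with pentamethylbenzene (CH2Cl2, −78 °C) then removes the four benzyl ethers and the benzyl ester without touching the alkene or the internal ester and gives 10.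

Step 4 (C–H olefination). The risks are incomplete conversion of the valuable acrylate, oxidation of the electron-rich arenes under Pd(II)/O2, and partial epimerisation of the α-acyloxy ester. The fallback replaces C–H activation by a halide-based Heck coupling; it sets out from 7 and comes back at 8. NBS (MeCN, 0 °C) brominates 7 para to the 3-methoxy group, the position ortho to the side chain, to give 2-(6-bromo-2,3-dimethoxyphenyl)acetic acid F10. A Heck reaction with 6 (Pd(OAc)2, P(o-tol)3, NaHCO3, Bu4NCl, DMF, 80 °C) gives 8 as the E-alkene.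

**Further compounds**
F1 | step 3 | methyl 3-(3,4-dimethoxyphenyl)-2-oxopropanoate | COC(=O)C(=O)Cc1ccc(OC)c(OC)c1
F2 | step 3 | methyl (2R)-3-(3,4-dimethoxyphenyl)-2-hydroxypropanoate | O[C@H](Cc1ccc(OC)c(OC)c1)C(=O)OC
F3 | step 5 | 2-(2,3-dihydroxyphenyl)acetic acid | OC(=O)Cc1cccc(O)c1O
F4 | step 5 | benzyl 2-[2,3-bis(benzyloxy)phenyl]acetate | O=C(Cc1cccc(OCc2ccccc2)c1OCc1ccccc1)OCc1ccccc1
F5 | step 5 | 2-[2,3-bis(benzyloxy)phenyl]acetic acid | OC(=O)Cc1cccc(OCc2ccccc2)c1OCc1ccccc1
F6 | step 5 | benzyl 2-{[3,4-bis(benzyloxy)phenyl]methyl}-3-oxobutanoate (racemic) | CC(=O)C(Cc1ccc(OCc2ccccc2)c(OCc2ccccc2)c1)C(=O)OCc1ccccc1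
F7 | step 5 | benzyl 3-[3,4-bis(benzyloxy)phenyl]-2-diazopropanoate | [N-]=[N+]=C(Cc1ccc(OCc2ccccc2)c(OCc2ccccc2)c1)C(=O)OCc1ccccc1
F8 | step 5 | benzyl (2R)-3-[3,4-bis(benzyloxy)phenyl]-2-(prop-2-enoyloxy)propanoate | C=CC(=O)O[C@H](Cc1ccc(OCc2ccccc2)c(OCc2ccccc2)c1)C(=O)OCc1ccccc1
F9 | step 5 | 2-[2,3-bis(benzyloxy)-6-[(1E)-3-{[(2R)-1-(benzyloxy)-3-[3,4-bis(benzyloxy)phenyl]-1-oxopropan-2-yl]oxy}-3-oxoprop-1-en-1-yl]phenyl]acetic acid | OC(=O)Cc1c(/C=C/C(=O)O[C@H](Cc2ccc(OCc3ccccc3)c(OCc3ccccc3)c2)C(=O)OCc2ccccc2)ccc(OCc2ccccc2)c1OCc1ccccc1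
F10 | step 4 | 2-(6-bromo-2,3-dimethoxyphenyl)acetic acid | OC(=O)Cc1c(Br)ccc(OC)c1OC
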